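**Plan**

1. Locants used in the text (drimane type): ring A = C1–C5 and C10, ring B = C5–C10, C11 = CH2OAr on C9, C23 = CH2O-acyl on C4; the target is (3R,4S,5S,8S,9R,10R).
2. Retrosynthetic cuts, in order: C3–H (ketone reduction), C11–OAr (Mitsunobu), C23–O–acyl, C8–OH (alkene hydration), C4–C23 (enolate alkylation), C2–C3 (closure of ring A, with a CO2Me helper on C2), C9–C11 (sulfur ylide), C10–C1 and C10–CH3 (enolate alkylations).
3. Forward: ring B is the ring of (S)-carvone, which supplies C5; methylation, then allylation anti to the isopropenyl group, set quaternary C10; the carbonyl carbon becomes C9(H)–C11H2OH; allyl and isopropenyl are then oxidised together into two ester arms.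
4. Feature that allows the key event: C3 lies between the unsubstituted methylene C2 and the fully substituted C4, and the two arms stand trans-diequatorial on C10 and C5 of ring B; an ester enolate at C2 can therefore acylate the C3 ester and close ring A trans-fused, and only this Claisen mode leaves an acidic hydrogen (on C2) between two carbonyl groups.
5. The helper then makes C4 the γ-carbon of a dianion: CH2OBn enters anti to the axial C10 methyl and C4 becomes quaternary; the helper leaves by Krapcho reaction; ring B is completed by hydration at C8 anti to the same methyl.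
6. C9 is set by axial ylide attack anti to the C10 methyl followed by invertive C–O to C–H exchange; C3 is set last by axial hydride delivery.

Key step: step 9

**Route**

Step 1
Reactants: 1 (S)-(+)-carvone
Product: 3 (5S,6RS)-2,6-dimethyl-5-(prop-1-en-2-yl)cyclohex-2-en-1-one, via lithium dienolate 2 (not isolated)
Conditions: LDA, THF, −78 °C; MeI, −78 → 0 °C
Reagents that add atoms: lithium diisopropylamide, CC(C)N([Li])C(C)C (lithium carried only by 2); iodomethane, CI
Why: Kinetic deprotonation at the only enolisable position gives the cross-conjugated dienolate 2, which is C-methylated (enolate alkylation); the new centre forms as an epimeric mixture that does not matter because it becomes trigonal again in step 2.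

Step 2
Reactants: 3 (5S,6RS)-2,6-dimethyl-5-(prop-1-en-2-yl)cyclohex-2-en-1-one
Product: 5 (5R,6R)-2,6-dimethyl-6-(prop-2-en-1-yl)-5-(prop-1-en-2-yl)cyclohex-2-en-1-one, via lithium enolate 4 (not isolated)
Conditions: LDA, THF, −78 °C; allyl bromide, −78 °C → rt
Reagents that add atoms: lithium diisopropylamide, CC(C)N([Li])C(C)C (lithium carried only by 4); allyl bromide, C=CCBr
Why: Enolate alkylation of the tetrasubstituted dienolate 4, in which allyl bromide should approach anti to the neighbouring isopropenyl group, sets the quaternary centre (future C10) with allyl trans and methyl cis to isopropenyl.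

Step 3
Reactants: 5 (5R,6R)-2,6-dimethyl-6-(prop-2-en-1-yl)-5-(prop-1-en-2-yl)cyclohex-2-en-1-one
Product: 6 (3R,7R,8R)-4,8-dimethyl-8-(prop-2-en-1-yl)-7-(prop-1-en-2-yl)-1-oxaspiro[2.5]oct-4-ene
Conditions: Me3S+ I−, n-BuLi, THF, −10 → 0 °C
Reagents that add atoms: trimethylsulfonium iodide, C[S+](C)C.[I-]
Why: Corey–Chaykovsky epoxidation, in which the sulfonium ylide adds 1,2 to the enone carbonyl along the axial trajectory anti to the pseudoaxial methyl on the neighbouring quaternary carbon (the other face is screened by that methyl or by a syn-axial isopropenyl group), so the new CH2 should sit anti to that methyl in spiro-epoxide 6.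

Step 4
Reactants: 6 (3R,7R,8R)-4,8-dimethyl-8-(prop-2-en-1-yl)-7-(prop-1-en-2-yl)-1-oxaspiro[2.5]oct-4-ene
Product: 7 [(1R,5R,6R)-2,6-dimethyl-6-(prop-2-en-1-yl)-5-(prop-1-en-2-yl)cyclohex-2-en-1-yl]methanol
Conditions: Pd2(dba)3·CHCl3 (cat.), n-Bu3P, HCO2H, Et3N, 1,4-dioxane, rt
Reagents that add atoms: none
Why: Formate hydrogenolysis of a vinyl epoxide through a π-allyl complex of zerovalent palladium, in which ionisation occurs with inversion and hydride is then passed from the metal to the more substituted allyl terminus on the metal face, so that C–O is exchanged for C–H with net inversion, the future C9 carries CH2OH cis to the quaternary methyl, and the trisubstituted alkene is kept.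

Step 5
Reactants: 7 [(1R,5R,6R)-2,6-dimethyl-6-(prop-2-en-1-yl)-5-(prop-1-en-2-yl)cyclohex-2-en-1-yl]methanol
Product: 8 tert-butyl{[(1R,5R,6R)-2,6-dimethyl-6-(prop-2-en-1-yl)-5-(prop-1-en-2-yl)cyclohex-2-en-1-yl]methoxy}diphenylsilane
Conditions: TBDPSCl, imidazole, DMF, rt
Reagents that add atoms: tert-butyl(chloro)diphenylsilane, CC(C)(C)[Si](Cl)(c1ccccc1)c1ccccc1
Why: Silylation of the primary alcohol with a group that should withstand base, oxidation and heat in steps 6 to 14; no stereocentre is touched.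

Step 6
Reactants: 8 tert-butyl{[(1R,5R,6R)-2,6-dimethyl-6-(prop-2-en-1-yl)-5-(prop-1-en-2-yl)cyclohex-2-en-1-yl]methoxy}diphenylsilane
Product: 10 (2RS)-2-[(1R,5R,6R)-5-({[tert-butyl(diphenyl)silyl]oxy}methyl)-6-(3-hydroxypropyl)-4,6-dimethylcyclohex-3-en-1-yl]propan-1-ol, via bis(9-BBN) adduct 9 (not isolated)
Conditions: 9-BBN, THF, 0 °C → rt; then NaOH, H2O2, 0 °C → rt
Reagents that add atoms: 9-borabicyclo[3.3.1]nonane, B1C2CCCC1CCC2 (boron carried only by 9); hydrogen peroxide, OO
Why: Anti-Markovnikov hydroboration–oxidation, in which 9-BBN should take both terminal alkenes and spare the hindered trisubstituted ring alkene; the new side-chain methine forms without control and is made trigonal again by enolisation before C4 is fixed in step 10.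

Step 7
Reactants: 10 (2RS)-2-[(1R,5R,6R)-5-({[tert-butyl(diphenyl)silyl]oxy}methyl)-6-(3-hydroxypropyl)-4,6-dimethylcyclohex-3-en-1-yl]propan-1-ol
Product: 11 (2RS)-2-[(1R,5R,6R)-5-({[tert-butyl(diphenyl)silyl]oxy}methyl)-6-(2-carboxyethyl)-4,6-dimethylcyclohex-3-en-1-yl]propanoic acid
Conditions: TEMPO (cat.), PhI(OAc)2, MeCN–H2O, rt
Reagents that add atoms: water, O
Why: Nitroxyl-catalysed oxidation with PhI(OAc)2 in aqueous acetonitrile should take both primary alcohols through the aldehyde hydrates to the acids and leave the alkene and the silyl ether alone.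

Step 8
Reactants: 11 (2RS)-2-[(1R,5R,6R)-5-({[tert-butyl(diphenyl)silyl]oxy}methyl)-6-(2-carboxyethyl)-4,6-dimethylcyclohex-3-en-1-yl]propanoic acid
Product: 12 methyl (2RS)-2-[(1R,5R,6R)-5-({[tert-butyl(diphenyl)silyl]oxy}methyl)-6-(3-methoxy-3-oxopropyl)-4,6-dimethylcyclohex-3-en-1-yl]propanoate
Conditions: TMSCHN2, PhMe–MeOH, 0 °C
Reagents that add atoms: (trimethylsilyl)diazomethane, C[Si](C)(C)C=[N+]=[N-]
Why: Methyl ester formation with the diazoalkane under neutral conditions; no stereocentre is touched.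

Step 9
Reactants: 12 methyl (2RS)-2-[(1R,5R,6R)-5-({[tert-butyl(diphenyl)silyl]oxy}methyl)-6-(3-methoxy-3-oxopropyl)-4,6-dimethylcyclohex-3-en-1-yl]propanoate
Product: 14 methyl (2RS,4R,4aR,8R,8aR)-8-({[tert-butyl(diphenyl)silyl]oxy}methyl)-4,7,8a-trimethyl-3-oxo-1,2,3,4,4a,5,8,8a-octahydronaphthalene-2-carboxylate, via potassium enolate 13 (not isolated)
Conditions: KOt-Bu, THF, 0 °C → rt; then AcOH
Reagents that add atoms: potassium tert-butoxide, CC(C)(C)[O-].[K+] (potassium carried only by 13)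
Why: Dieckmann (intramolecular Claisen) condensation: tert-butoxide reversibly forms the ester enolate at C2, which adds to the C3 ester carbonyl, methoxide leaves, and the β-keto ester is drained as its potassium enolate 13. The closest known reaction type is the Dieckmann cyclisation of a heptanedioate to a 2-alkoxycarbonylcyclohexanone. Ring A closes in the 6-(enolexo)-exo-trig mode, and it can only close trans-fused because the two arms stand trans-diequatorial on C10 and C5 of ring B. No permanent stereocentre is created: C2 carries the helper ester and stays labile, and C4 equilibrates to the equatorial methyl epimer before it is made quaternary in step 10. The selectivity needed is between the two Claisen modes (C2 onto C3, or C4 onto the arm ester); all steps are reversible and only the first mode gives a product with an acidic hydrogen between two carbonyl groups, because C4 would be quaternary in the other product, so the equilibrium should end at 13.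

Step 10
Reactants: 14 methyl (2RS,4R,4aR,8R,8aR)-8-({[tert-butyl(diphenyl)silyl]oxy}methyl)-4,7,8a-trimethyl-3-oxo-1,2,3,4,4a,5,8,8a-octahydronaphthalene-2-carboxylate
Product: 16 methyl (2RS,4S,4aS,8R,8aR)-4-[(benzyloxy)methyl]-8-({[tert-butyl(diphenyl)silyl]oxy}methyl)-4,7,8a-trimethyl-3-oxo-1,2,3,4,4a,5,8,8a-octahydronaphthalene-2-carboxylate, via sodium lithium dianion 15 (not isolated)
Conditions: NaH, THF, 0 °C; n-BuLi, 0 °C; BnOCH2Cl, −78 → 0 °C; then AcOH
Reagents that add atoms: sodium hydride, [Na+].[H-], and n-butyllithium, [Li]CCCC (metals carried only by 15); benzyl chloromethyl ether, ClCOCc1ccccc1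
Why: γ-Alkylation of a β-keto ester dianion, in which the second deprotonation can only take place at C4, the more reactive γ-carbon of 15 attacks the chloromethyl ether, and the electrophile should enter anti to the axial C10 methyl, so that C4 becomes quaternary with CH2OBn equatorial and CH3 axial.

Step 11
Reactants: 16 methyl (2RS,4S,4aS,8R,8aR)-4-[(benzyloxy)methyl]-8-({[tert-butyl(diphenyl)silyl]oxy}methyl)-4,7,8a-trimethyl-3-oxo-1,2,3,4,4a,5,8,8a-octahydronaphthalene-2-carboxylate
Product: 17 (1S,4aR,5R,8aS)-1-[(benzyloxy)methyl]-5-({[tert-butyl(diphenyl)silyl]oxy}methyl)-1,4a,6-trimethyl-3,4,4a,5,8,8a-hexahydronaphthalen-2(1H)-one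
Conditions: LiCl, H2O, DMSO, 150 °C
Reagents that add atoms: none
Why: Krapcho dealkoxycarbonylation, in which chloride demethylates the ester and the β-keto carboxylate loses CO2, removes the helper carbon from C2 without touching quaternary C4.

Step 12
Reactants: 17 (1S,4aR,5R,8aS)-1-[(benzyloxy)methyl]-5-({[tert-butyl(diphenyl)silyl]oxy}methyl)-1,4a,6-trimethyl-3,4,4a,5,8,8a-hexahydronaphthalen-2(1H)-one
Product: 18 (1S,4aR,5R,6S,8aS)-1-[(benzyloxy)methyl]-5-({[tert-butyl(diphenyl)silyl]oxy}methyl)-6-hydroxy-1,4a,6-trimethyloctahydronaphthalen-2(1H)-one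
Conditions: Co(acac)2 (cat.), PhSiH3, O2 (1 atm), THF–i-PrOH, rt
Reagents that add atoms: dioxygen, O=O
Why: Mukaiyama hydration, in which hydrogen atom transfer from a cobalt hydride to C7 gives the tertiary C8 radical (Markovnikov) that should be trapped by O2 on the face anti to the 1,3-related axial C10 methyl, giving the equatorial tertiary alcohol with the C8 methyl axial.

Step 13
Reactants: 18 (1S,4aR,5R,6S,8aS)-1-[(benzyloxy)methyl]-5-({[tert-butyl(diphenyl)silyl]oxy}methyl)-6-hydroxy-1,4a,6-trimethyloctahydronaphthalen-2(1H)-one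
Product: 19 (1S,4aR,5R,6S,8aS)-5-({[tert-butyl(diphenyl)silyl]oxy}methyl)-6-hydroxy-1-(hydroxymethyl)-1,4a,6-trimethyloctahydronaphthalen-2(1H)-one
Conditions: H2 (1 atm), Pd/C, EtOAc, rt
Reagents that add atoms: none
Why: Hydrogenolysis of the benzyl ether over palladium on carbon; with the ring alkene already hydrated nothing else is reducible and no stereocentre is touched.

Step 14
Reactants: 19 (1S,4aR,5R,6S,8aS)-5-({[tert-butyl(diphenyl)silyl]oxy}methyl)-6-hydroxy-1-(hydroxymethyl)-1,4a,6-trimethyloctahydronaphthalen-2(1H)-one; 20 angelic acid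
Product: 22 [(1S,4aR,5R,6S,8aS)-5-({[tert-butyl(diphenyl)silyl]oxy}methyl)-6-hydroxy-1,4a,6-trimethyl-2-oxodecahydronaphthalen-1-yl]methyl (2Z)-2-methylbut-2-enoate, via mixed anhydride 21 (not isolated)
Conditions: 2,4,6-Cl3C6H2COCl, Et3N, PhMe, rt; then 19, PhMe, 80 °C
Reagents that add atoms: 2,4,6-trichlorobenzoyl chloride, ClC(=O)c1c(Cl)cc(Cl)cc1Cl (acyl group carried only by 21)
Why: Yamaguchi-type esterification through mixed anhydride 21, run without a nucleophilic amine catalyst so that the Z double bond should not isomerise; the primary alcohol reacts and the tertiary one does not.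

Step 15
Reactants: 22 [(1S,4aR,5R,6S,8aS)-5-({[tert-butyl(diphenyl)silyl]oxy}methyl)-6-hydroxy-1,4a,6-trimethyl-2-oxodecahydronaphthalen-1-yl]methyl (2Z)-2-methylbut-2-enoate
Product: 23 [(1S,4aR,5R,6S,8aS)-6-hydroxy-5-(hydroxymethyl)-1,4a,6-trimethyl-2-oxodecahydronaphthalen-1-yl]methyl (2Z)-2-methylbut-2-enoate
Conditions: TBAF, AcOH, THF, rt
Reagents that add atoms: none
Why: Fluoride-induced cleavage of the silyl ether, buffered with acetic acid so that the angelate should neither migrate nor isomerise.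

Step 16
Reactants: 23 [(1S,4aR,5R,6S,8aS)-6-hydroxy-5-(hydroxymethyl)-1,4a,6-trimethyl-2-oxodecahydronaphthalen-1-yl]methyl (2Z)-2-methylbut-2-enoate; 24 umbelliferone (7-hydroxy-2H-chromen-2-one)
Product: 25 [(1S,4aR,5R,6S,8aS)-6-hydroxy-1,4a,6-trimethyl-2-oxo-5-{[(2-oxo-2H-chromen-7-yl)oxy]methyl}decahydronaphthalen-1-yl]methyl (2Z)-2-methylbut-2-enoate
Conditions: PPh3, DIAD, THF, 0 °C → rt
Reagents that add atoms: none
Why: Mitsunobu etherification, in which the phenol is acidic enough to protonate the betaine and then displaces the oxyphosphonium group at the primary C11 carbon while the tertiary alcohol and the ketone stay inert; no stereocentre is touched.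

Step 17
Reactants: 25 [(1S,4aR,5R,6S,8aS)-6-hydroxy-1,4a,6-trimethyl-2-oxo-5-{[(2-oxo-2H-chromen-7-yl)oxy]methyl}decahydronaphthalen-1-yl]methyl (2Z)-2-methylbut-2-enoate
Product: 26 [(1S,2R,4aR,5R,6S,8aS)-2,6-dihydroxy-1,4a,6-trimethyl-5-{[(2-oxo-2H-chromen-7-yl)oxy]methyl}decahydronaphthalen-1-yl]methyl (2Z)-2-methylbut-2-enoate
Conditions: NaBH4, CeCl3·7H2O, MeOH–THF, −40 °C; then AcOH
Reagents that add atoms: none
Why: Luche-type borohydride reduction, in which hydride should add to the C3 ketone along the axial trajectory (the equatorial side is screened by the two C4 substituents) to give the equatorial alcohol cis to the C10 methyl, while the coumarin lactone and the angelate are not reduced at low temperature and the cold acidic quench guards against acyl migration.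

**Compound list**

1 | (S)-(+)-carvone, (5S)-2-methyl-5-(prop-1-en-2-yl)cyclohex-2-en-1-one | CC(=C)[C@H]1CC=C(C)C(=O)C1 | starting material
2 | lithium dienolate of 1 (not isolated) | CC(=C)[C@H]1CC=C(C)C(O[Li])=C1 | intermediate
3 | (5S,6RS)-2,6-dimethyl-5-(prop-1-en-2-yl)cyclohex-2-en-1-one (C6 epimers) | CC(=C)[C@H]1CC=C(C)C(=O)C1C | intermediate
4 | lithium enolate of 3 (not isolated) | CC(=C)[C@H]1CC=C(C)C(O[Li])=C1C | intermediate
5 | (5R,6R)-2,6-dimethyl-6-(prop-2-en-1-yl)-5-(prop-1-en-2-yl)cyclohex-2-en-1-one | CC(=C)[C@H]1CC=C(C)C(=O)[C@]1(C)CC=C | intermediate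
6 | (3R,7R,8R)-4,8-dimethyl-8-(prop-2-en-1-yl)-7-(prop-1-en-2-yl)-1-oxaspiro[2.5]oct-4-ene | CC(=C)[C@H]1CC=C(C)[C@]2(CO2)[C@]1(C)CC=C | intermediate
7 | [(1R,5R,6R)-2,6-dimethyl-6-(prop-2-en-1-yl)-5-(prop-1-en-2-yl)cyclohex-2-en-1-yl]methanol | CC(=C)[C@H]1CC=C(C)[C@@H](CO)[C@]1(C)CC=C | intermediate
8 | tert-butyl{[(1R,5R,6R)-2,6-dimethyl-6-(prop-2-en-1-yl)-5-(prop-1-en-2-yl)cyclohex-2-en-1-yl]methoxy}diphenylsilane | CC(=C)[C@H]1CC=C(C)[C@@H](CO[Si](c2ccccc2)(c2ccccc2)C(C)(C)C)[C@]1(C)CC=C | intermediate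
9 | bis(9-borabicyclo[3.3.1]nonan-9-yl) adduct of 8, boron on both terminal carbons (not isolated) | CC(CB2C3CCCC2CCC3)[C@H]1CC=C(C)[C@@H](CO[Si](c2ccccc2)(c2ccccc2)C(C)(C)C)[C@]1(C)CCCB1C2CCCC1CCC2 | intermediate
10 | (2RS)-2-[(1R,5R,6R)-5-({[tert-butyl(diphenyl)silyl]oxy}methyl)-6-(3-hydroxypropyl)-4,6-dimethylcyclohex-3-en-1-yl]propan-1-ol | OCC(C)[C@H]1CC=C(C)[C@@H](CO[Si](c2ccccc2)(c2ccccc2)C(C)(C)C)[C@]1(C)CCCO | intermediate
11 | (2RS)-2-[(1R,5R,6R)-5-({[tert-butyl(diphenyl)silyl]oxy}methyl)-6-(2-carboxyethyl)-4,6-dimethylcyclohex-3-en-1-yl]propanoic acid | OC(=O)C(C)[C@H]1CC=C(C)[C@@H](CO[Si](c2ccccc2)(c2ccccc2)C(C)(C)C)[C@]1(C)CCC(O)=O | intermediate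
12 | methyl (2RS)-2-[(1R,5R,6R)-5-({[tert-butyl(diphenyl)silyl]oxy}methyl)-6-(3-methoxy-3-oxopropyl)-4,6-dimethylcyclohex-3-en-1-yl]propanoate | COC(=O)C(C)[C@H]1CC=C(C)[C@@H](CO[Si](c2ccccc2)(c2ccccc2)C(C)(C)C)[C@]1(C)CCC(=O)OC | intermediate
13 | potassium enolate of 14, enolate between the ester-bearing ring carbon and the ketone carbon (not isolated) | COC(=O)C1=C(O[K])[C@H](C)[C@H]2CC=C(C)[C@@H](CO[Si](c3ccccc3)(c3ccccc3)C(C)(C)C)[C@]2(C)C1 | intermediate
14 | methyl (2RS,4R,4aR,8R,8aR)-8-({[tert-butyl(diphenyl)silyl]oxy}methyl)-4,7,8a-trimethyl-3-oxo-1,2,3,4,4a,5,8,8a-octahydronaphthalene-2-carboxylate (keto form of a keto–enol pair) | COC(=O)C1C(=O)[C@H](C)[C@H]2CC=C(C)[C@@H](CO[Si](c3ccccc3)(c3ccccc3)C(C)(C)C)[C@]2(C)C1 | intermediate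
15 | sodium lithium dianion of 14, ester enolate plus ketone enolate toward the methyl-bearing carbon (not isolated) | COC(O[Na])=C1C(O[Li])=C(C)[C@H]2CC=C(C)[C@@H](CO[Si](c3ccccc3)(c3ccccc3)C(C)(C)C)[C@]2(C)C1 | intermediate
16 | methyl (2RS,4S,4aS,8R,8aR)-4-[(benzyloxy)methyl]-8-({[tert-butyl(diphenyl)silyl]oxy}methyl)-4,7,8a-trimethyl-3-oxo-1,2,3,4,4a,5,8,8a-octahydronaphthalene-2-carboxylate | COC(=O)C1C(=O)[C@](C)(COCc3ccccc3)[C@H]2CC=C(C)[C@@H](CO[Si](c4ccccc4)(c4ccccc4)C(C)(C)C)[C@]2(C)C1 | intermediate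
17 | (1S,4aR,5R,8aS)-1-[(benzyloxy)methyl]-5-({[tert-butyl(diphenyl)silyl]oxy}methyl)-1,4a,6-trimethyl-3,4,4a,5,8,8a-hexahydronaphthalen-2(1H)-one | O=C1[C@](C)(COCc3ccccc3)[C@H]2CC=C(C)[C@@H](CO[Si](c4ccccc4)(c4ccccc4)C(C)(C)C)[C@]2(C)CC1 | intermediate
18 | (1S,4aR,5R,6S,8aS)-1-[(benzyloxy)methyl]-5-({[tert-butyl(diphenyl)silyl]oxy}methyl)-6-hydroxy-1,4a,6-trimethyloctahydronaphthalen-2(1H)-one | O=C1[C@](C)(COCc3ccccc3)[C@H]2CC[C@](C)(O)[C@@H](CO[Si](c4ccccc4)(c4ccccc4)C(C)(C)C)[C@]2(C)CC1 | intermediate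
19 | (1S,4aR,5R,6S,8aS)-5-({[tert-butyl(diphenyl)silyl]oxy}methyl)-6-hydroxy-1-(hydroxymethyl)-1,4a,6-trimethyloctahydronaphthalen-2(1H)-one | O=C1[C@](C)(CO)[C@H]2CC[C@](C)(O)[C@@H](CO[Si](c3ccccc3)(c3ccccc3)C(C)(C)C)[C@]2(C)CC1 | intermediate
20 | angelic acid, (2Z)-2-methylbut-2-enoic acid | C/C=C(/C)C(O)=O | starting material
21 | (2Z)-2-methylbut-2-enoic 2,4,6-trichlorobenzoic anhydride (not isolated) | C/C=C(/C)C(=O)OC(=O)c1c(Cl)cc(Cl)cc1Cl | intermediate
22 | [(1S,4aR,5R,6S,8aS)-5-({[tert-butyl(diphenyl)silyl]oxy}methyl)-6-hydroxy-1,4a,6-trimethyl-2-oxodecahydronaphthalen-1-yl]methyl (2Z)-2-methylbut-2-enoate | C/C=C(/C)C(=O)OC[C@]1(C)[C@H]2CC[C@](C)(O)[C@@H](CO[Si](c3ccccc3)(c3ccccc3)C(C)(C)C)[C@]2(C)CCC1=O | intermediate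
23 | [(1S,4aR,5R,6S,8aS)-6-hydroxy-5-(hydroxymethyl)-1,4a,6-trimethyl-2-oxodecahydronaphthalen-1-yl]methyl (2Z)-2-methylbut-2-enoate | C/C=C(/C)C(=O)OC[C@]1(C)[C@H]2CC[C@](C)(O)[C@@H](CO)[C@]2(C)CCC1=O | intermediate
24 | umbelliferone, 7-hydroxy-2H-chromen-2-one | Oc1ccc2ccc(=O)oc2c1 | starting material
25 | [(1S,4aR,5R,6S,8aS)-6-hydroxy-1,4a,6-trimethyl-2-oxo-5-{[(2-oxo-2H-chromen-7-yl)oxy]methyl}decahydronaphthalen-1-yl]methyl (2Z)-2-methylbut-2-enoate | C/C=C(/C)C(=O)OC[C@]1(C)[C@H]2CC[C@](C)(O)[C@@H](COc3ccc4ccc(=O)oc4c3)[C@]2(C)CCC1=O | intermediate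
26 | [(1S,2R,4aR,5R,6S,8aS)-2,6-dihydroxy-1,4a,6-trimethyl-5-{[(2-oxo-2H-chromen-7-yl)oxy]methyl}decahydronaphthalen-1-yl]methyl (2Z)-2-methylbut-2-enoate | C/C=C(/C)C(=O)OC[C@]1(C)[C@H]2CC[C@](C)(O)[C@@H](COc3ccc4ccc(=O)oc4c3)[C@]2(C)CC[C@H]1O | target

**Count and risks**

Total step count: 17. Longest linear sequence: 17 steps, from 1 to 26; 20 and 24 are commercial and enter in steps 14 and 16.

The three steps most likely to fail:

Step 4. The allyl complex may form slowly because the C–O bond has to become pseudoaxial, hydride may be delivered to the far allyl terminus (giving the tetrasubstituted alkene), or the complex may collapse by β-hydride elimination to a diene. Fallback: setting out from 6, a Meinwald rearrangement (MgBr2·OEt2, CH2Cl2, −40 °C) should shift a hydride from the epoxide CH2 to the allylic carbon on the face anti to the departing oxygen and give (1R,5R,6R)-2,6-dimethyl-6-(prop-2-en-1-yl)-5-(prop-1-en-2-yl)cyclohex-2-ene-1-carbaldehyde F1. This aldehyde is reduced at once (NaBH4, MeOH, −20 °C), before the double bond can move into conjugation, and the route is rejoined at 7.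

Step 10. The dianion may be O-alkylated by the hard chloromethyl ether, or may react incompletely at the hindered tertiary γ-carbon. Fallback: setting out from 14, the same dianion is quenched with monomeric formaldehyde; this aldol addition forms the C–C bond without an alkyl halide and should follow the same facial preference. It should give methyl (2RS,4S,4aS,8R,8aR)-8-({[tert-butyl(diphenyl)silyl]oxy}methyl)-4-(hydroxymethyl)-4,7,8a-trimethyl-3-oxo-1,2,3,4,4a,5,8,8a-octahydronaphthalene-2-carboxylate F2. Its primary alcohol is then benzylated under acid catalysis (benzyl 2,2,2-trichloroacetimidate, cat. TfOH, CH2Cl2, 0 °C), and the route is rejoined at 16.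

Step 16. Substitution at the β-branched C11 carbon may be slow, so that the oxyphosphonium intermediate is diverted to alkylation of the hydrazide or to ring closure by the C8 hydroxyl. Fallback: setting out from 23, the primary alcohol is converted (MsCl, Et3N, CH2Cl2, 0 °C) into [(1S,4aR,5R,6S,8aS)-6-hydroxy-5-{[(methanesulfonyl)oxy]methyl}-1,4a,6-trimethyl-2-oxodecahydronaphthalen-1-yl]methyl (2Z)-2-methylbut-2-enoate F3. This sulfonate is displaced by the cesium salt of 24 (Cs2CO3, DMF, 60 °C) in a phenoxide alkylation, and the route is rejoined at 25.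

**Further compounds**

F1 | step 4 | (1R,5R,6R)-2,6-dimethyl-6-(prop-2-en-1-yl)-5-(prop-1-en-2-yl)cyclohex-2-ene-1-carbaldehyde | CC(=C)[C@H]1CC=C(C)[C@@H](C=O)[C@]1(C)CC=C
F2 | step 10 | methyl (2RS,4S,4aS,8R,8aR)-8-({[tert-butyl(diphenyl)silyl]oxy}methyl)-4-(hydroxymethyl)-4,7,8a-trimethyl-3-oxo-1,2,3,4,4a,5,8,8a-octahydronaphthalene-2-carboxylate | COC(=O)C1C(=O)[C@](C)(CO)[C@H]2CC=C(C)[C@@H](CO[Si](c3ccccc3)(c3ccccc3)C(C)(C)C)[C@]2(C)C1
F3 | step 16 | [(1S,4aR,5R,6S,8aS)-6-hydroxy-5-{[(methanesulfonyl)oxy]methyl}-1,4a,6-trimethyl-2-oxodecahydronaphthalen-1-yl]methyl (2Z)-2-methylbut-2-enoate | C/C=C(/C)C(=O)OC[C@]1(C)[C@H]2CC[C@](C)(O)[C@@H](COS(C)(=O)=O)[C@]2(C)CCC1=O
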